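## Retrosynthetic overview

- The target is a 2,5-bis(4-hydroxyphenyl)oxolane whose C3 and C4 each carry a resorcinol ring. Each resorcinol ring is fused through its C3a–C7a edge to a trans-2-(4-hydroxyphenyl)-3-(3,5-dihydroxyphenyl)-2,3-dihydrofuran ring (O1, C2, C3, C3a, C7a).
- Cutting C3–C3a and O1–C2 in both dihydrofuran rings gives the oxolane tetraphenol and two molecules of a 4-hydroxystilbene. Forward, this is a twofold oxidative phenol–stilbene [3+2] annulation in one flask.
- The oxolane comes from a C2-symmetric 1,4-diaryl-2,3-diarylbutane-1,4-diol by ring closure with inversion at one carbinol. The diol comes from CBS reduction of the 1,4-diketone, and the diketone from a (2S,3S)-2,3-diarylsuccinyl unit made by auxiliary-controlled oxidative enolate homocoupling.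
- Every oxygen that must stay inert in the oxidation is carried as an acetate instead of a methyl ether. This makes the oxolane's 4-oxyphenyl rings electron-poor and the stilbene's resorcinol ring a poor nucleophile, and the last step becomes a mild transesterification.
- Ring order: oxolane first (step 8), then both dihydrofuran rings together (step 11).

Key step: step 11

Remark on the chemistry: the (2S,3S) sense of step 4 is assigned from the usual chelated Z-enolate model of (S)-4-benzyl-2-oxazolidinone imides. If the coupling follows the opposite facial sense, the (R)-auxiliary is used and nothing else changes.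

## Route

Step 1
Reactants: 1 methyl 3,5-dihydroxyphenylacetate
Product: 2 methyl 3,5-bis(benzyloxy)phenylacetate
Conditions: BnBr (2.2 equiv), K2CO3, DMF, 50 °C
Reagents that add atoms: benzyl bromide, BrCc1ccccc1
Why: Williamson ether synthesis in which the two phenoxides are benzylated under carbonate conditions that leave the ester and its benzylic methylene untouched; no stereocentre is formed.

Step 2
Reactants: 2 methyl 3,5-bis(benzyloxy)phenylacetate
Product: 3 3,5-bis(benzyloxy)phenylacetic acid
Conditions: LiOH·H2O, THF/MeOH/H2O, rt; then 1 M HCl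
Reagents that add atoms: lithium hydroxide, [Li+].[OH-]
Why: Ester saponification frees the acid for attachment of the auxiliary, the benzyl ethers are inert and no stereocentre is involved.

Step 3
Reactants: 3 3,5-bis(benzyloxy)phenylacetic acid; 4 (S)-4-benzyl-2-oxazolidinone
Product: 6 (S)-4-benzyl-3-{[3,5-bis(benzyloxy)phenyl]acetyl}oxazolidin-2-one, via mixed pivalic anhydride 5 (not isolated)
Conditions: PivCl, Et3N, THF, −20 °C; then 4, LiCl, −20 °C → rt
Reagents that add atoms: none
Why: N-Acylation of the Evans auxiliary through the mixed pivalic anhydride (LiCl/Et3N protocol) gives the imide without touching the C4 stereocentre of the auxiliary, the only one present.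

Step 4
Reactants: 6 (S)-4-benzyl-3-{[3,5-bis(benzyloxy)phenyl]acetyl}oxazolidin-2-one (two molecules)
Product: 8 (2S,3S)-2,3-bis[3,5-bis(benzyloxy)phenyl]-1,4-bis[(S)-4-benzyl-2-oxooxazolidin-3-yl]butane-1,4-dione, via lithium Z-enolate 7 (not isolated)
Conditions: LDA, THF, −78 °C; then TiCl4, −78 → 0 °C
Reagents that add atoms: none
Why: Oxidative enolate homocoupling of a chiral N-arylacetyl oxazolidinone, in which one-electron oxidation of the chelated Z-enolate by Ti(IV) lets two α-carbons join, each on the face anti to the C4 benzyl group of its auxiliary, which should set both new centres as S and give the C2-symmetric (2S,3S)-diarylsuccinyl unit.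

Step 5
Reactants: 8 the bis-imide
Product: 9 S,S′-diethyl (2S,3S)-2,3-bis[3,5-bis(benzyloxy)phenyl]butanebis(thioate)
Conditions: EtSH, n-BuLi, THF, 0 °C; then aq NH4Cl
Reagents that add atoms: ethanethiol (used as its lithium salt), CCS
Why: Thiolysis of N-acyl oxazolidinones with lithium ethanethiolate attacks the exocyclic carbonyl even in hindered imides and, being weakly basic and run cold, should leave the two α-aryl stereocentres untouched while returning the auxiliary.

Step 6
Reactants: 9 the bis(thioester); 10 4-acetoxyphenylboronic acid (2.5 equiv)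
Product: 11 (2S,3S)-1,4-bis(4-acetoxyphenyl)-2,3-bis[3,5-bis(benzyloxy)phenyl]butane-1,4-dione
Conditions: Pd2(dba)3 (cat.), P(2-furyl)3, CuTC (3 equiv), THF, 50 °C
Reagents that add atoms: none
Why: Liebeskind–Srogl ketone synthesis, a Pd(0)/copper(I) carboxylate-mediated coupling of a thioester with an arylboronic acid that runs without base, so the aryl acetates survive and the two enolisable α-aryl stereocentres should not epimerise.

Step 7
Reactants: 11 the 1,4-diketone
Product: 12 (1S,2S,3S,4S)-1,4-bis(4-acetoxyphenyl)-2,3-bis[3,5-bis(benzyloxy)phenyl]butane-1,4-diol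
Conditions: Me-CBS (cat., the enantiomer that gives 1S,4S), BH3·SMe2, THF, −20 °C; then MeOH
Reagents that add atoms: none
Why: Corey–Bakshi–Shibata reduction in which, with the aryl group as the large substituent, the chosen Me-CBS enantiomer should deliver hydride to give the S carbinol at both ketones, a sense that coincides with the Felkin–Anh preference of the α-aryl ketone (1,2-syn), so reagent and substrate control reinforce each other.

Step 8
Reactants: 12 the C2-symmetric diol
Product: 14 (2S,3S,4S,5R)-2,5-bis(4-acetoxyphenyl)-3,4-bis[3,5-bis(benzyloxy)phenyl]oxolane (2,3-cis-3,4-trans-4,5-trans), via monomesylate 13 (not isolated)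
Conditions: MsCl (1.05 equiv), Et3N, CH2Cl2, −20 °C → rt
Reagents that add atoms: none
Why: Cyclodehydration of a 1,4-diol through its monosulfonate (5-exo-tet SN2 Williamson closure) in which, the diol being C2-symmetric, either hydroxyl can be mesylated with the same result, the mesylated carbon is inverted (S to R, aryl trans to its neighbour) and the attacking carbinol is retained (aryl cis to its neighbour), while the electron-poor 4-acetoxyphenyl group disfavours ionisation.

Step 9
Reactants: 14 the tetrabenzyl oxolane
Product: 15 (2S,3S,4S,5R)-2,5-bis(4-acetoxyphenyl)-3,4-bis(3,5-dihydroxyphenyl)oxolane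
Conditions: H2 (1 atm), Pd/C, EtOAc, rt
Reagents that add atoms: none
Why: Hydrogenolysis of aryl benzyl ethers on Pd/C in a neutral aprotic solvent is much faster than cleavage of the benzylic C–O bonds of the oxolane and should leave the aryl acetates and all four stereocentres untouched.

Step 10
Reactants: 16 resveratrol triacetate, (E)-3,5,4′-triacetoxystilbene
Product: 17 3,5-di-O-acetylresveratrol, (E)-3,5-diacetoxy-4′-hydroxystilbene
Conditions: Novozym 435 (Candida antarctica lipase B), n-BuOH, t-BuOMe, 40 °C
Reagents that add atoms: none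
Why: Lipase-catalysed regioselective alcoholysis, in which this lipase is known to prefer the 4′-position of resveratrol esters, should free the one phenol that has to be oxidised and keep the resorcinol ring acetylated; no stereocentre is involved.

Step 11
Reactants: 15 the oxolane tetraphenol; 17 3,5-di-O-acetylresveratrol (2.6 equiv)
Product: 19 hexaacetate of the target with four free phenols (both dihydrobenzofuran rings (2S,3S)), via mono-annulated dihydrobenzofuran 18 (not isolated)
Conditions: PhI(OAc)2 (2.6 equiv) and 17, co-added by syringe pump to 15 in HFIP/CH2Cl2, −20 → 0 °C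
Reagents that add atoms: none
Why: Proposed new method: PhI(OAc)2 in HFIP should take the only conjugated and most easily oxidised phenol, that of 17, to its phenoxenium/quinone-methide cation, whose C8 is attacked in Friedel–Crafts fashion by the resorcinol carbon of 15 that is para to one hydroxyl and ortho to the oxolane-bearing carbon (bond C3–C3a); the p-quinone methide so formed is closed by the neighbouring hydroxyl (bond O1–C2), and the sequence repeats on the second resorcinol ring of 18. The closest known reactions are the oxidative 8–10′ dimerisation of resveratrol to ε-viniferin with two-electron metal oxidants, iodine(III)/HFIP phenol–arene cross-couplings and oxidative phenol–alkene [3+2] annulations. Each dihydrofuran ring closes by 5-exo-trig oxa-1,6-addition onto the exocyclic C=C bond of the quinone methide, which restores the phenol. C2 of each ring is set in this closure anti to the C3 aryl group (trans, reversible through the quinone methide and so also the thermodynamic outcome), whereas C3 is set in the C–C bond formation by the face of C8 that the chiral oxolane exposes, the only control element present, so the required (2S,3S) sense on both rings is not assured. Cross- over homo-coupling should be secured by slow co-addition that keeps free 17 scarce relative to 15, by the acetates that make the stilbene's own resorcinol ring a poor nucleophile, and by the 4-acetoxyphenyl groups that keep the oxolane inert to oxidation and to ionisation in HFIP; site selectivity rests on the known preference of 5-alkylresorcinols to react para to a hydroxyl and not between the two.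

Step 12
Reactants: 19 the hexaacetate
Product: 20 CNP0270490.1 (target)
Conditions: K2CO3 (cat.), MeOH, Ar, 0 °C → rt; then AcOH
Reagents that add atoms: none
Why: Zemplén-type transesterification of the six aryl acetates with catalytic carbonate in methanol under argon is mild enough that the benzylic ethers of the two dihydrobenzofurans and of the oxolane, and all eight stereocentres, should remain untouched.

## Compound list

1 | methyl 3,5-dihydroxyphenylacetate | COC(=O)Cc1cc(O)cc(O)c1 | starting material
2 | methyl 3,5-bis(benzyloxy)phenylacetate | COC(=O)Cc1cc(OCc2ccccc2)cc(OCc2ccccc2)c1 | intermediate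
3 | 3,5-bis(benzyloxy)phenylacetic acid | OC(=O)Cc1cc(OCc2ccccc2)cc(OCc2ccccc2)c1 | intermediate
4 | (S)-4-benzyl-2-oxazolidinone | O=C1N[C@@H](Cc2ccccc2)CO1 | starting material
5 | mixed anhydride of 3 with pivalic acid | CC(C)(C)C(=O)OC(=O)Cc1cc(OCc2ccccc2)cc(OCc2ccccc2)c1 | intermediate (not isolated)
6 | (S)-4-benzyl-3-{[3,5-bis(benzyloxy)phenyl]acetyl}oxazolidin-2-one | O=C(Cc1cc(OCc2ccccc2)cc(OCc2ccccc2)c1)N1[C@@H](Cc2ccccc2)COC1=O | intermediate
7 | lithium Z-enolate of 6 | [Li]O/C(=C\c1cc(OCc2ccccc2)cc(OCc2ccccc2)c1)N1[C@@H](Cc2ccccc2)COC1=O | intermediate (not isolated)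
8 | (2S,3S)-2,3-bis[3,5-bis(benzyloxy)phenyl]-1,4-bis[(S)-4-benzyl-2-oxooxazolidin-3-yl]butane-1,4-dione | O=C([C@H](c1cc(OCc2ccccc2)cc(OCc2ccccc2)c1)[C@@H](c1cc(OCc2ccccc2)cc(OCc2ccccc2)c1)C(=O)N1[C@@H](Cc2ccccc2)COC1=O)N1[C@@H](Cc2ccccc2)COC1=O | intermediate
9 | S,S′-diethyl (2S,3S)-2,3-bis[3,5-bis(benzyloxy)phenyl]butanebis(thioate) | CCSC(=O)[C@H](c1cc(OCc2ccccc2)cc(OCc2ccccc2)c1)[C@@H](c1cc(OCc2ccccc2)cc(OCc2ccccc2)c1)C(=O)SCC | intermediate
10 | 4-acetoxyphenylboronic acid | CC(=O)Oc1ccc(B(O)O)cc1 | starting material
11 | (2S,3S)-1,4-bis(4-acetoxyphenyl)-2,3-bis[3,5-bis(benzyloxy)phenyl]butane-1,4-dione | CC(=O)Oc1ccc(cc1)C(=O)[C@H](c1cc(OCc2ccccc2)cc(OCc2ccccc2)c1)[C@@H](c1cc(OCc2ccccc2)cc(OCc2ccccc2)c1)C(=O)c1ccc(OC(C)=O)cc1 | intermediate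
12 | (1S,2S,3S,4S)-1,4-bis(4-acetoxyphenyl)-2,3-bis[3,5-bis(benzyloxy)phenyl]butane-1,4-diol | CC(=O)Oc1ccc(cc1)[C@@H](O)[C@H](c1cc(OCc2ccccc2)cc(OCc2ccccc2)c1)[C@@H](c1cc(OCc2ccccc2)cc(OCc2ccccc2)c1)[C@H](O)c1ccc(OC(C)=O)cc1 | intermediate
13 | mono-methanesulfonate of 12 | CC(=O)Oc1ccc(cc1)[C@@H](O)[C@H](c1cc(OCc2ccccc2)cc(OCc2ccccc2)c1)[C@@H](c1cc(OCc2ccccc2)cc(OCc2ccccc2)c1)[C@H](OS(C)(=O)=O)c1ccc(OC(C)=O)cc1 | intermediate (not isolated)
14 | (2S,3S,4S,5R)-2,5-bis(4-acetoxyphenyl)-3,4-bis[3,5-bis(benzyloxy)phenyl]oxolane (2,3-cis-3,4-trans-4,5-trans) | C(c1ccccc1)Oc1cc(OCc2ccccc2)cc(c1)[C@@H]1[C@@H](c2cc(OCc3ccccc3)cc(OCc3ccccc3)c2)[C@H](c2ccc(OC(C)=O)cc2)O[C@@H]1c1ccc(OC(C)=O)cc1 | intermediate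
15 | (2S,3S,4S,5R)-2,5-bis(4-acetoxyphenyl)-3,4-bis(3,5-dihydroxyphenyl)oxolane | Oc1cc(O)cc(c1)[C@@H]1[C@@H](c2cc(O)cc(O)c2)[C@H](c2ccc(OC(C)=O)cc2)O[C@@H]1c1ccc(OC(C)=O)cc1 | intermediate (key-step precursor)
16 | resveratrol triacetate, (E)-3,5,4′-triacetoxystilbene | CC(=O)Oc1ccc(/C=C/c2cc(OC(C)=O)cc(OC(C)=O)c2)cc1 | starting material
17 | 3,5-di-O-acetylresveratrol, (E)-3,5-diacetoxy-4′-hydroxystilbene | CC(=O)Oc1cc(/C=C/c2ccc(O)cc2)cc(OC(C)=O)c1 | intermediate (key-step precursor)
18 | mono-annulated intermediate: 15 with one (2S,3S)-2-(4-hydroxyphenyl)-3-(3,5-diacetoxyphenyl)-2,3-dihydrofuran ring fused to the resorcinol ring on oxolane C3, the other resorcinol ring free (either ring may react first) | Oc1ccc([C@H]2Oc3cc(O)cc([C@@H]4[C@@H](c5cc(O)cc(O)c5)[C@H](c5ccc(OC(C)=O)cc5)O[C@@H]4c4ccc(OC(C)=O)cc4)c3[C@@H]2c2cc(OC(C)=O)cc(OC(C)=O)c2)cc1 | intermediate (not isolated)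
19 | hexaacetate of the target: acetates on the two oxolane 4-oxyphenyl groups and on the four oxygens of the two 3-(3,5-dioxyphenyl) groups; free OH at C6 of both benzofurans and on both 2-(4-hydroxyphenyl) groups | Oc1ccc([C@H]2Oc3cc(O)cc([C@@H]4[C@@H](c5cc(O)cc6c5[C@H](c5cc(OC(C)=O)cc(OC(C)=O)c5)[C@@H](c5ccc(O)cc5)O6)[C@H](c5ccc(OC(C)=O)cc5)O[C@@H]4c4ccc(OC(C)=O)cc4)c3[C@@H]2c2cc(OC(C)=O)cc(OC(C)=O)c2)cc1 | intermediate (key-step product)
20 | CNP0270490.1 | Oc1ccc([C@H]2Oc3cc(O)cc([C@@H]4[C@@H](c5cc(O)cc6c5[C@H](c5cc(O)cc(O)c5)[C@@H](c5ccc(O)cc5)O6)[C@H](c5ccc(O)cc5)O[C@@H]4c4ccc(O)cc4)c3[C@@H]2c2cc(O)cc(O)c2)cc1 | target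

## Step count and risks

Total step count: 12. Longest linear sequence: 11 steps (1 → 20 through steps 1–9, 11 and 12); step 10 is a one-step side branch.

**Step 11 (Proposed new method).**
- What may go wrong: the oxidised stilbene may dimerise with itself (8–3′ or 8–O–4′ coupling) faster than it is captured by the resorcinol rings. The rings may be attacked at the carbon between the two hydroxyls. Facial selectivity at C8 may be poor and give diastereomeric rings. The product phenols may be over-oxidised.
- Fallback: it sets out from 15 and comes back to the route at 20. It builds the rings without oxidation, by the known o-quinone methide/sulfur ylide [4+1] annulation.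
  - Condensation of 15 with 3,5-diacetoxybenzaldehyde and sodium p-toluenesulfinate (HCO2H/H2O, rt) is the known three-component route to 2-(α-sulfonylbenzyl)phenols and reacts at the same carbon para to a hydroxyl. It would give the bis(sulfone) F1 and form C3–C3a.
  - Cs2CO3 in MeCN/CH2Cl2 would eliminate sulfinate to the o-quinone methides. The ylide from [4-(tert-butyldimethylsilyloxy)benzyl]dimethylsulfonium tetrafluoroborate would add to the exocyclic carbon and be displaced by the phenoxide. This would give the bis(trans-dihydrobenzofuran) silyl ether F2 and form C2–C3 and O1–C2.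
  - K2CO3/MeOH would then remove the acetates and the aryl silyl ethers together and give 20.
  - Acetyl migration among the phenols in the basic stage is of no consequence, since every acetate is removed. A chiral sulfide of the isothiocineole type offers a handle for reagent control of the ring sense.

**Step 6.**
- What may go wrong: acyl transfer at the two hindered α-aryl thioesters may be slow, so the reaction stalls at the mono-ketone, and the α-aryl centres may epimerise on prolonged heating.
- Fallback: it sets out from 8 and comes back at 11. It replaces the thioester coupling by acyl substitution on a Weinreb amide.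
  - Transamination of 8 with Me2AlN(OMe)Me (from AlMe3 and MeNHOMe·HCl, CH2Cl2, 0 °C) would give the bis(Weinreb amide) F3 and release the auxiliary.
  - Addition of 4-(tert-butyldimethylsilyloxy)phenylmagnesium bromide (THF, −20 °C) would give the bis(silyl ether) diketone F4. The chelated tetrahedral adducts shield the α-centres until quench.
  - TBAF/AcOH would give the bisphenol diketone F5, and Ac2O/pyridine would return 11.

**Step 8.**
- What may go wrong: the benzylic mesylate may ionise, with loss of stereochemical fidelity at the displaced carbon, Friedel–Crafts capture by the neighbouring dibenzyloxyphenyl ring (indane formation) or elimination to an alkene.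

Further compounds
F1 | step 11 | 15 carrying on each resorcinol ring, at the carbon between the oxolane-bearing carbon and a hydroxyl, a (3,5-diacetoxyphenyl)(p-tolylsulfonyl)methyl group (epimers at the sulfone carbons) | Oc1cc(O)c(C(c2cc(OC(C)=O)cc(OC(C)=O)c2)S(=O)(=O)c2ccc(C)cc2)c(c1)[C@@H]1[C@@H](c2cc(O)cc(O)c2C(c2cc(OC(C)=O)cc(OC(C)=O)c2)S(=O)(=O)c2ccc(C)cc2)[C@H](c2ccc(OC(C)=O)cc2)O[C@@H]1c1ccc(OC(C)=O)cc1
F2 | step 11 | 19 with tert-butyldimethylsilyl ethers on the two 2-(4-oxyphenyl) groups of the dihydrobenzofurans | CC(C)(C)[Si](C)(C)Oc1ccc([C@H]2Oc3cc(O)cc([C@@H]4[C@@H](c5cc(O)cc6c5[C@H](c5cc(OC(C)=O)cc(OC(C)=O)c5)[C@@H](c5ccc(O[Si](C)(C)C(C)(C)C)cc5)O6)[C@H](c5ccc(OC(C)=O)cc5)O[C@@H]4c4ccc(OC(C)=O)cc4)c3[C@@H]2c2cc(OC(C)=O)cc(OC(C)=O)c2)cc1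
F3 | step 6 | (2S,3S)-2,3-bis[3,5-bis(benzyloxy)phenyl]-N1,N4-dimethoxy-N1,N4-dimethylbutanediamide | CON(C)C(=O)[C@H](c1cc(OCc2ccccc2)cc(OCc2ccccc2)c1)[C@@H](c1cc(OCc2ccccc2)cc(OCc2ccccc2)c1)C(=O)N(C)OC
F4 | step 6 | (2S,3S)-2,3-bis[3,5-bis(benzyloxy)phenyl]-1,4-bis[4-(tert-butyldimethylsilyloxy)phenyl]butane-1,4-dione | CC(C)(C)[Si](C)(C)Oc1ccc(cc1)C(=O)[C@H](c1cc(OCc2ccccc2)cc(OCc2ccccc2)c1)[C@@H](c1cc(OCc2ccccc2)cc(OCc2ccccc2)c1)C(=O)c1ccc(O[Si](C)(C)C(C)(C)C)cc1
F5 | step 6 | (2S,3S)-2,3-bis[3,5-bis(benzyloxy)phenyl]-1,4-bis(4-hydroxyphenyl)butane-1,4-dione | Oc1ccc(cc1)C(=O)[C@H](c1cc(OCc2ccccc2)cc(OCc2ccccc2)c1)[C@@H](c1cc(OCc2ccccc2)cc(OCc2ccccc2)c1)C(=O)c1ccc(O)cc1
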